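Both phloroglucinol rings A are made last. In each half, ring A is fused to ring C along C4a–C8a, which in a 2-aryl-2,3-dihydropyran-4-one is the enone C=C; a bromine at C4a turns this bond into an alkyne equivalent for 1-methoxy-1,3-bis(trimethylsilyloxy)butadiene. One operation forms C8–C8a and C4a–C5 twice and, through loss of HBr and methanol, gives both 5,7-dihydroxy arenes. The precursor is the 3',3'''-linked biaryl bis(5-bromodihydropyranone) with C2 (S), C2'' (R) and C3'' (R) already set; the C3'' oxygen rides through as a TES ether, so no flavanone is enolised or desymmetrised afterwards.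

Key step: step 9

Assumption: the (S)-BINOL–Ti(OiPr)4 catalyst is taken to deliver the diene to the Si face of aryl aldehydes (the sense it shows in aldehyde allylation); if a check on the first batch shows the opposite sense, (R)-BINOL is used and nothing else changes.

Step 1
Reactants: 1 4-(benzyloxy)-3-bromobenzaldehyde; 2 (E)-1-methoxy-3-(trimethylsilyloxy)buta-1,3-diene
Product: 4 (S)-2-[4-(benzyloxy)-3-bromophenyl]-2,3-dihydro-4H-pyran-4-one, via silyl aldol adduct 3 (not isolated)
Conditions: Ti(OiPr)4 (10 mol%), (S)-BINOL (20 mol%), 4 Å sieves, Et2O, −20 °C; then TFA, CH2Cl2, 0 °C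
Reagents that add atoms: none
Why: Catalytic asymmetric hetero-Diels–Alder reaction of an aryl aldehyde with Danishefsky's diene, here by the Mukaiyama aldol pathway followed by acid-induced ring closure with loss of the methoxy and silyl groups; the BINOL–titanium complex blocks one aldehyde face so that the diene adds to the Si face and C2 is formed as S.

Step 2
Reactants: 4 (S)-2-[4-(benzyloxy)-3-bromophenyl]-2,3-dihydro-4H-pyran-4-one
Product: 5 (S)-2-[4-(benzyloxy)-3-(4,4,5,5-tetramethyl-1,3,2-dioxaborolan-2-yl)phenyl]-2,3-dihydro-4H-pyran-4-one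
Conditions: B2pin2 (1.2 equiv), Pd(dppf)Cl2 (3 mol%), KOAc, 1,4-dioxane, 85 °C
Reagents that add atoms: bis(pinacolato)diboron, CC1(C)OB(OC1(C)C)B1OC(C)(C)C(C)(C)O1
Why: Miyaura borylation of the aryl bromide, in which KOAc is too weak a base to enolise the pyranone, so the C2 centre and the vinylogous ester should be untouched.

Step 3
Reactants: 4 (S)-2-[4-(benzyloxy)-3-bromophenyl]-2,3-dihydro-4H-pyran-4-one
Product: 8 (2R,3R)-2-[4-(benzyloxy)-3-bromophenyl]-3-hydroxy-2,3-dihydro-4H-pyran-4-one, via silyl dienol ether 6 (not isolated), via silyloxy epoxide 7 (not isolated)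
Conditions: TMSOTf, Et3N, CH2Cl2, −20 °C; then DMDO (1.05 equiv), acetone–CH2Cl2, −78 → −20 °C; then aqueous citric acid, THF, 0 °C
Reagents that add atoms: dimethyldioxirane, CC1(C)OO1
Why: Rubottom oxidation: soft enolisation at C3 gives the cross-conjugated silyl dienol ether, dimethyldioxirane epoxidises its electron-richer C3=C4 bond on the face anti to the C2 aryl group, and the epoxide collapses to the α-hydroxy ketone, which sets C3 trans to C2 (2R,3R; the change of the C2 descriptor from S to R is a priority effect only).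

Step 4
Reactants: 8 (2R,3R)-2-[4-(benzyloxy)-3-bromophenyl]-3-hydroxy-2,3-dihydro-4H-pyran-4-one
Product: 9 (2R,3R)-2-[4-(benzyloxy)-3-bromophenyl]-3-(triethylsilyloxy)-2,3-dihydro-4H-pyran-4-one
Conditions: TESCl, imidazole, DMF, 0 °C → rt
Reagents that add atoms: chlorotriethylsilane, CC[Si](Cl)(CC)CC
Why: Standard silylation of a secondary alcohol; TES is chosen because it should survive steps 5 and 6 and fall off in the acidic work-up of step 9.

Step 5
Reactants: 5 (S)-2-[4-(benzyloxy)-3-(4,4,5,5-tetramethyl-1,3,2-dioxaborolan-2-yl)phenyl]-2,3-dihydro-4H-pyran-4-one; 9 (2R,3R)-2-[4-(benzyloxy)-3-bromophenyl]-3-(triethylsilyloxy)-2,3-dihydro-4H-pyran-4-one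
Product: 10 (2R,3R)-2-{4-(benzyloxy)-3-[2-(benzyloxy)-5-((2S)-4-oxo-3,4-dihydro-2H-pyran-2-yl)phenyl]phenyl}-3-(triethylsilyloxy)-2,3-dihydro-4H-pyran-4-one
Conditions: Pd(OAc)2 (3 mol%), SPhos (6 mol%), K3PO4, toluene–H2O (10:1), 60 °C
Reagents that add atoms: none
Why: Suzuki–Miyaura cross-coupling of two ortho-alkoxy aryl partners with a catalyst suited to hindered biaryls; only two ortho substituents flank the new bond, so no atropisomers arise, and the mild phosphate base should leave the three stereocentres alone.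

Step 6
Reactants: 10 (2R,3R)-2-{4-(benzyloxy)-3-[2-(benzyloxy)-5-((2S)-4-oxo-3,4-dihydro-2H-pyran-2-yl)phenyl]phenyl}-3-(triethylsilyloxy)-2,3-dihydro-4H-pyran-4-one
Product: 11 (2R,3R)-5-bromo-2-{4-(benzyloxy)-3-[2-(benzyloxy)-5-((2S)-5-bromo-4-oxo-3,4-dihydro-2H-pyran-2-yl)phenyl]phenyl}-3-(triethylsilyloxy)-2,3-dihydro-4H-pyran-4-one
Conditions: Br2 (2.1 equiv), CH2Cl2, −78 °C; then Et3N, −78 → 0 °C
Reagents that add atoms: bromine, BrBr
Why: α-Bromination of the two β-alkoxy enones by addition of bromine to each enol ether C=C (pyranone C5=C6) and amine-induced loss of HBr; at −78 °C the enol ethers should react far faster than the benzyloxyarene rings.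

Step 7
Reactants: 12 methyl acetoacetate
Product: 13 methyl 3-(trimethylsilyloxy)but-2-enoate (E/Z mixture)
Conditions: TMSCl, Et3N, hexane, rt
Reagents that add atoms: chlorotrimethylsilane, C[Si](C)(C)Cl
Why: O-Silylation of the enol form of a β-keto ester (silyl enol ether formation).

Step 8
Reactants: 13 methyl 3-(trimethylsilyloxy)but-2-enoate
Product: 14 1-methoxy-1,3-bis(trimethylsilyloxy)buta-1,3-diene
Conditions: LDA, THF, −78 °C; then TMSCl, −78 °C → rt; distilled and used fresh
Reagents that add atoms: chlorotrimethylsilane, C[Si](C)(C)Cl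
Why: Kinetic γ-deprotonation of the silyloxy enoate and O-silylation of the dienolate give the 1,3-bis(silyloxy) diene (Chan's diene); the C1=C2 geometry is of no consequence.

Step 9
Reactants: 11 (2R,3R)-5-bromo-2-{4-(benzyloxy)-3-[2-(benzyloxy)-5-((2S)-5-bromo-4-oxo-3,4-dihydro-2H-pyran-2-yl)phenyl]phenyl}-3-(triethylsilyloxy)-2,3-dihydro-4H-pyran-4-one; 14 1-methoxy-1,3-bis(trimethylsilyloxy)buta-1,3-diene
Product: 17 4',4'''-di-O-benzyl ether of 18, via twofold cycloadduct 15 (not isolated), via persilylated biflavanone 16 (not isolated)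
Conditions: 14 (5 equiv), TMSOTf (0.3 equiv), CH2Cl2, −78 → −20 °C; then 2,6-lutidine (8 equiv), TMSOTf (2.2 equiv), −20 → 20 °C; then 1 M HCl, THF–MeOH, rt
Reagents that add atoms: none
Why: Proposed new method: TMSOTf silylates each enone oxygen to a 4-silyloxy-pyrylium-type oxocarbenium ion, the CH2 terminus of 14 adds to its C8a (flavanone numbering; the enone β carbon) to make C8–C8a, and the resulting α-bromo silyl enol ether attacks the dioxygenated allyl cation at the former ketene acetal carbon to make C4a–C5, so that each ring A closes in a stepwise formal [4+2] by a 6-(enolexo)-exo-trig Mukaiyama-type step and C4a becomes quaternary (15). The closest known reactions are the Diels–Alder/aromatisation sequences of 1,3-dioxygenated silyloxydienes with bromoquinones and with 3-acyl- or 3-cyanochromones, and the TMSOTf-mediated conjugate addition of 1,3-bis(silyloxy)dienes to chromones; a β-alkoxy-α-bromo enone has not been used in this role. Further TMSOTf with 2,6-lutidine ionises each C5 ketal (loss of MeOSiMe3), a C8 proton is removed, and the 4a-bromo-4a,8a-dihydro diene should lose HBr under the driving force of aromatisation to give 16, which acid desilylates at the four phenols and at O3''. Bromine at C4a serves twice: it raises the electrophilicity of the vinylogous ester, and it is the leaving group that brings the adduct to the arene oxidation state without an oxidant. The stereocentres formed at C4a, C5 and C8a vanish on aromatisation, and C2, C2'' and C3'' are kept because no base able to enolise the C4 ketones is present. The step needs the orientation that puts oxygen at C5 and C7, which charge matching secures (the most nucleophilic diene carbon meets the most electrophilic acceptor carbon, C8a), and only the [4+2] mode can close a six-membered ring, since a [3+3] closure onto C4 would give a bridged bicycle.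

Step 10
Reactants: 17 4',4'''-di-O-benzyl ether of 18
Product: 18 (2R,3R)-3,5,7-trihydroxy-2-{4-hydroxy-3-[2-hydroxy-5-((2S)-5,7-dihydroxy-4-oxochroman-2-yl)phenyl]phenyl}chroman-4-one
Conditions: H2 (1 atm), Pd/C (10 wt%), EtOAc–MeOH, rt
Reagents that add atoms: none
Why: Hydrogenolysis of the two aryl benzyl ethers over palladium; the ring C2–O bonds are hindered secondary benzylic aryl ethers that should react far more slowly under these neutral conditions, and no stereocentre is touched.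

Compound list
1 | 4-(benzyloxy)-3-bromobenzaldehyde | O=Cc1ccc(OCc2ccccc2)c(Br)c1 | starting material
2 | (E)-1-methoxy-3-(trimethylsilyloxy)buta-1,3-diene (Danishefsky's diene) | CO/C=C/C(=C)O[Si](C)(C)C | starting material
3 | (S,E)-5-[4-(benzyloxy)-3-bromophenyl]-1-methoxy-5-(trimethylsilyloxy)pent-1-en-3-one | CO/C=C/C(=O)C[C@@H](c1ccc(OCc2ccccc2)c(Br)c1)O[Si](C)(C)C | intermediate (not isolated)
4 | (S)-2-[4-(benzyloxy)-3-bromophenyl]-2,3-dihydro-4H-pyran-4-one | O=C1C[C@@H](c2ccc(OCc3ccccc3)c(Br)c2)OC=C1 | intermediate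
5 | (S)-2-[4-(benzyloxy)-3-(4,4,5,5-tetramethyl-1,3,2-dioxaborolan-2-yl)phenyl]-2,3-dihydro-4H-pyran-4-one | O=C1C[C@@H](c2ccc(OCc3ccccc3)c(B4OC(C)(C)C(C)(C)O4)c2)OC=C1 | intermediate
6 | (S)-2-[4-(benzyloxy)-3-bromophenyl]-4-(trimethylsilyloxy)-2H-pyran | C[Si](C)(C)OC1=C[C@@H](c2ccc(OCc3ccccc3)c(Br)c2)OC=C1 | intermediate (not isolated)
7 | (2R,3R,4R)-2-[4-(benzyloxy)-3-bromophenyl]-3,4-epoxy-4-(trimethylsilyloxy)-3,4-dihydro-2H-pyran, epoxide oxygen anti to the aryl group | C[Si](C)(C)O[C@]12C=CO[C@H](c3ccc(OCc4ccccc4)c(Br)c3)[C@H]1O2 | intermediate (not isolated)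
8 | (2R,3R)-2-[4-(benzyloxy)-3-bromophenyl]-3-hydroxy-2,3-dihydro-4H-pyran-4-one (2,3-trans) | O=C1[C@H](O)[C@@H](c2ccc(OCc3ccccc3)c(Br)c2)OC=C1 | intermediate
9 | (2R,3R)-2-[4-(benzyloxy)-3-bromophenyl]-3-(triethylsilyloxy)-2,3-dihydro-4H-pyran-4-one | O=C1[C@H](O[Si](CC)(CC)CC)[C@@H](c2ccc(OCc3ccccc3)c(Br)c2)OC=C1 | intermediate
10 | (2R,3R)-2-{4-(benzyloxy)-3-[2-(benzyloxy)-5-((2S)-4-oxo-3,4-dihydro-2H-pyran-2-yl)phenyl]phenyl}-3-(triethylsilyloxy)-2,3-dihydro-4H-pyran-4-one | O=C1C[C@@H](c2ccc(OCc6ccccc6)c(-c3cc([C@H]4OC=CC(=O)[C@@H]4O[Si](CC)(CC)CC)ccc3OCc6ccccc6)c2)OC=C1 | intermediate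
11 | (2R,3R)-5-bromo-2-{4-(benzyloxy)-3-[2-(benzyloxy)-5-((2S)-5-bromo-4-oxo-3,4-dihydro-2H-pyran-2-yl)phenyl]phenyl}-3-(triethylsilyloxy)-2,3-dihydro-4H-pyran-4-one; the 6,6'-bis(benzyloxy)biphenyl-3,3'-diyl bis(5-bromo-2,3-dihydro-4H-pyran-4-one) with a trans C3 silyloxy group on one ring | O=C1C[C@@H](c2ccc(OCc6ccccc6)c(-c3cc([C@H]4OC=C(Br)C(=O)[C@@H]4O[Si](CC)(CC)CC)ccc3OCc6ccccc6)c2)OC=C1Br | intermediate (key-step precursor)
12 | methyl acetoacetate | COC(=O)CC(C)=O | starting material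
13 | methyl 3-(trimethylsilyloxy)but-2-enoate (E/Z mixture) | COC(=O)C=C(C)O[Si](C)(C)C | intermediate
14 | 1-methoxy-1,3-bis(trimethylsilyloxy)buta-1,3-diene | COC(O[Si](C)(C)C)=CC(O[Si](C)(C)C)=C | intermediate
15 | twofold cycloadduct of 11: each ring C carries a fused 4a-bromo-5-methoxy-5,7-bis(trimethylsilyloxy)-4a,5,8,8a-tetrahydro ring A (cis fusion expected; configuration at C4a, C5, C8a and their primed counterparts undefined and lost later) | O=C1C[C@@H](c2ccc(OCc6ccccc6)c(-c3cc([C@H]4OC5CC(O[Si](C)(C)C)=CC(OC)(O[Si](C)(C)C)C5(Br)C(=O)[C@@H]4O[Si](CC)(CC)CC)ccc3OCc6ccccc6)c2)OC2CC(O[Si](C)(C)C)=CC(OC)(O[Si](C)(C)C)C12Br | intermediate (not isolated)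
16 | 4',4'''-di-O-benzyl-5,7,5'',7''-tetrakis-O-(trimethylsilyl)-3''-O-(triethylsilyl) derivative of 18 | O=C1C[C@@H](c2ccc(OCc6ccccc6)c(-c3cc([C@H]4Oc5cc(O[Si](C)(C)C)cc(O[Si](C)(C)C)c5C(=O)[C@@H]4O[Si](CC)(CC)CC)ccc3OCc6ccccc6)c2)Oc2cc(O[Si](C)(C)C)cc(O[Si](C)(C)C)c21 | intermediate (not isolated)
17 | (2R,3R)-2-{4-(benzyloxy)-3-[2-(benzyloxy)-5-((2S)-5,7-dihydroxy-4-oxochroman-2-yl)phenyl]phenyl}-3,5,7-trihydroxychroman-4-one | O=C1C[C@@H](c2ccc(OCc6ccccc6)c(-c3cc([C@H]4Oc5cc(O)cc(O)c5C(=O)[C@@H]4O)ccc3OCc6ccccc6)c2)Oc2cc(O)cc(O)c21 | intermediate (key-step product)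
18 | (2R,3R)-3,5,7-trihydroxy-2-{4-hydroxy-3-[2-hydroxy-5-((2S)-5,7-dihydroxy-4-oxochroman-2-yl)phenyl]phenyl}chroman-4-one (CNP0201582.1) | O=C1C[C@@H](c2ccc(O)c(-c3cc([C@H]4Oc5cc(O)cc(O)c5C(=O)[C@@H]4O)ccc3O)c2)Oc2cc(O)cc(O)c21 | target

Total step count: 10 (steps 7 and 8 prepare the diene).
Longest linear sequence: 7 steps (1, 3, 4, 5, 6, 9, 10).

Steps most likely to fail

1. Step 9. The annulation may stop at the open-chain conjugate adduct if silyl transfer outruns the second C–C bond formation. Bromine may be removed reductively (halophilic attack) instead of as HBr, which would leave a dihydro ring that can aromatise only by expelling the ring oxygen. Lewis-acid ionisation of the p-alkoxybenzylic C2–O bonds may erode the stereocentres. The fallback uses known flavonoid chemistry with rings A brought in preformed; it sets out from 1 and comes back at 18. Claisen–Schmidt condensation of 1 with commercial 1-[2,4-bis(benzyloxy)-6-hydroxyphenyl]ethan-1-one (KOH, EtOH–THF) should give the 2'-hydroxychalcone F1, which NaOAc in refluxing ethanol cyclises to the racemic flavanone F2. Kinetic resolution by asymmetric transfer hydrogenation (RuCl(p-cymene)(TsDPEN), HCO2H–Et3N, with the catalyst antipode that reduces the 2R ketone) should leave the (S)-flavanone F3 and turn its enantiomer into the cis-flavan-4-ol F4, which is separated. One part of F3 is borylated as in step 2 to the pinacol boronate F5. The other part is taken through the operations of steps 3 and 4: the silyl enol ether F6, the silyloxy epoxide F7, the trans-3-hydroxyflavanone F8 and its TES ether F9. Suzuki coupling of F5 with F9 as in step 5 should give the hexa-O-benzyl biflavanoid TES ether F10. Hydrogenolysis over Pd/C in EtOAc–MeOH containing a little aqueous HCl then removes the six benzyl groups and the silyl group to reach 18.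

2. Step 3. The oxidant may attack the C5=C6 enol ether of 6 instead of C3=C4, or the ring oxygen may be lost by β-elimination during enolisation. The fallback sets out from 4 and comes back at 8: direct α'-acetoxylation with Mn(OAc)3·2H2O in refluxing benzene (oxidation of the enone through its trivalent manganese enolate, a known trans-selective reaction of 2-substituted dihydropyranones) should give the trans-3-acetoxy pyranone F11, and acid-catalysed methanolysis (HCl, MeOH, 0 °C → rt) releases 8.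

3. Step 5. Protodeboronation of the ortho-alkoxy arylboronate and hydroxide addition to the vinylogous esters may outrun transmetalation. The fallback sets out from 4 and comes back at 10: stannylation (hexamethylditin, Pd(PPh3)4, toluene, 100 °C) gives the aryl trimethylstannane F12, and a base-free Stille coupling with 9 (Pd(PPh3)4, CuI, DMF, 60 °C) should give 10.

Further compounds
F1 | step 9 | (E)-1-[2,4-bis(benzyloxy)-6-hydroxyphenyl]-3-[4-(benzyloxy)-3-bromophenyl]prop-2-en-1-one | O=C(/C=C/c1ccc(OCc2ccccc2)c(Br)c1)c1c(O)cc(OCc2ccccc2)cc1OCc1ccccc1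
F2 | step 9 | racemic 5,7-bis(benzyloxy)-2-[4-(benzyloxy)-3-bromophenyl]chroman-4-one | O=C1CC(c2ccc(OCc3ccccc3)c(Br)c2)Oc2cc(OCc3ccccc3)cc(OCc3ccccc3)c21
F3 | step 9 | (S)-5,7-bis(benzyloxy)-2-[4-(benzyloxy)-3-bromophenyl]chroman-4-one | O=C1C[C@@H](c2ccc(OCc3ccccc3)c(Br)c2)Oc2cc(OCc3ccccc3)cc(OCc3ccccc3)c21
F4 | step 9 | (2R,4R)-5,7-bis(benzyloxy)-2-[4-(benzyloxy)-3-bromophenyl]chroman-4-ol (2,4-cis) | O[C@@H]1C[C@H](c2ccc(OCc3ccccc3)c(Br)c2)Oc2cc(OCc3ccccc3)cc(OCc3ccccc3)c21
F5 | step 9 | (S)-5,7-bis(benzyloxy)-2-[4-(benzyloxy)-3-(4,4,5,5-tetramethyl-1,3,2-dioxaborolan-2-yl)phenyl]chroman-4-one | O=C1C[C@@H](c2ccc(OCc3ccccc3)c(B4OC(C)(C)C(C)(C)O4)c2)Oc2cc(OCc3ccccc3)cc(OCc3ccccc3)c21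
F6 | step 9 | (S)-5,7-bis(benzyloxy)-2-[4-(benzyloxy)-3-bromophenyl]-4-(trimethylsilyloxy)-2H-chromene | C[Si](C)(C)OC1=C[C@@H](c2ccc(OCc3ccccc3)c(Br)c2)Oc2cc(OCc3ccccc3)cc(OCc3ccccc3)c21
F7 | step 9 | 3,4-epoxide of F6, (2R,3R) at C2 and C3, epoxide oxygen anti to the C2 aryl group | C[Si](C)(C)O[C@]12c3c(OCc4ccccc4)cc(OCc4ccccc4)cc3O[C@H](c3ccc(OCc4ccccc4)c(Br)c3)[C@H]1O2
F8 | step 9 | (2R,3R)-5,7-bis(benzyloxy)-2-[4-(benzyloxy)-3-bromophenyl]-3-hydroxychroman-4-one | O=C1[C@H](O)[C@@H](c2ccc(OCc3ccccc3)c(Br)c2)Oc2cc(OCc3ccccc3)cc(OCc3ccccc3)c21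
F9 | step 9 | (2R,3R)-5,7-bis(benzyloxy)-2-[4-(benzyloxy)-3-bromophenyl]-3-(triethylsilyloxy)chroman-4-one | O=C1[C@H](O[Si](CC)(CC)CC)[C@@H](c2ccc(OCc3ccccc3)c(Br)c2)Oc2cc(OCc3ccccc3)cc(OCc3ccccc3)c21
F10 | step 9 | 4',5,7,4''',5'',7''-hexa-O-benzyl-3''-O-(triethylsilyl) derivative of 18 | O=C1C[C@@H](c2ccc(OCc6ccccc6)c(-c3cc([C@H]4Oc5cc(OCc6ccccc6)cc(OCc6ccccc6)c5C(=O)[C@@H]4O[Si](CC)(CC)CC)ccc3OCc6ccccc6)c2)Oc2cc(OCc6ccccc6)cc(OCc6ccccc6)c21
F11 | step 3 | (2R,3R)-2-[4-(benzyloxy)-3-bromophenyl]-4-oxo-3,4-dihydro-2H-pyran-3-yl acetate | O=C1[C@H](OC(C)=O)[C@@H](c2ccc(OCc3ccccc3)c(Br)c2)OC=C1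
F12 | step 5 | (S)-2-[4-(benzyloxy)-3-(trimethylstannyl)phenyl]-2,3-dihydro-4H-pyran-4-one | O=C1C[C@@H](c2ccc(OCc3ccccc3)c([Sn](C)(C)C)c2)OC=C1
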